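common to all: electrophile 0.050 M
- eta: nucleophile 1.4 equiv; run made earlier
- delta: nucleophile 2 equiv; run made earlier
- teal: nucleophile 1.30 equiv; time 2.5 h
- ochre: nucleophile 1.70 equiv; time 2.5 h
- blue: nucleophile 1.00 equiv; time 2.5 h

- eta (time / min: electrophile / %, target / %): 20.0: 94.0, 5.8; 40.0: 90.8, 8.7; 60.0: 83.9, 12.4; 80.0: 80.0, 13.1
- delta (time / min: electrophile / %, target / %): 20.0: 92.0, 8.5; 40.0: 85.6, 10.8; 60.0: 78.0, 13.7; 80.0: 72.0, 19.3

(standard deviation of a reading: 1 percentage point)

- the numbers in the tables scatter by 1 percentage point (one standard deviation)

1. part of the electrophile that has reacted at the end, teal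
2. part of the electrophile that has reacted at the end, ochre
3. part of the electrophile that has reacted at the end, blue
4. what raising the equivalents of nucleophile from its lowest to its highest value here does to the part of the electrophile that has reacted (changes below 5 percentage points count as none) (it rises / it falls / no change)

1. Early on, I divided the electrophile lost in the delta run by that lost in the eta run at the same reading, so that time dropped out. The ratio read 1.33 at 20.0 min and 1.40 at 80.0 min, with a scatter of 1 percentage point on each reading, against 1.43 for the equivalents. So I took the rate as proportional to electrophile left times nucleophile left, which is overall second order.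

2. I wrote x for the part of the electrophile reacted and b for the equivalents charged. Taking one nucleophile per electrophile, the amounts left, as fractions of the electrophile charge, are 1 − x and b − x. Then ln[(b − x)/(b(1 − x))] = (b − 1) × pace × time, and for b = 1 it becomes x/(1 − x) = pace × time.

3. The last reading of delta gave a pace of 0.00222 min⁻¹ and that of eta gave 0.00216 min⁻¹. I kept their mean, 0.00219 min⁻¹. This pace, the rate of x divided by (1 − x)(b − x), which equals the rate constant times the electrophile charge, is the quantity I carried.

4. Over 2.5 h, pace × time came to 0.328. My reckoning gave 31.0% for teal, 38.6% for ochre and 24.7% for blue.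

5. The forecast gave 31% for teal, 38.5% for ochre and 24.5% for blue, and for the trend, it rises. Its words were: “Conversion clearly rises with equivalents.”

6. The flask gave 32.6% for teal, 40.2% for ochre and 26.3% for blue; from blue to ochre, it rises, by 14 points.

    electrophile + nucleophile → acid set free + target (k = 2.35 M⁻¹ h⁻¹)
    nucleophile + acid set free ⇌ protonated nucleophile, settled at all times (K = 2400 M⁻¹)
    electrophile + acid set free → side product A (k = 2.15 M⁻¹ h⁻¹)
    nucleophile + target → over-reaction product (k = 1.03 M⁻¹ h⁻¹)
    electrophile + target → side product B (k = 7.38 M⁻¹ h⁻¹)

The nearest settings above teal at which its answer moved by 5 points were 1.56 equiv of nucleophile, with the time and other amounts held, and 3.01 h, with all amounts held. Read back through the same formula from the ochre answer, the pace came to 0.00233 min⁻¹. For a further flask like ochre but with 0.12 M of electrophile, I scaled pace × time with the charge to 0.788, which gave 64.1%, and that flask stood at 67.9%.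

The readings come from a simulation with constants of no real substance, and the scatter is random.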